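## The problem

Target 18 is made of two constitutionally identical (2S)-7-hydroxy-5-methoxyflavan (2-phenylchroman) units that share one methylene carbon. This carbon is bonded to C8 of one unit (unit A) and to C6 of the other (unit B). The ring count is modest, two benzopyrans, but the bridge is unsymmetrical. In each phloroglucinol-type ring C6 and C8 are both ortho to the C7 hydroxyl and similarly nucleophilic, so the 8–CH2–6' connection has to be enforced and cannot be left to innate preference. The only stereocentres are C2 and C2', both S and ten bonds apart. Neither can direct the other, so the configuration must come from a reagent, most economically once, in a monomer that serves for both halves. Each stereocentre is a benzylic carbon that carries the ring oxygen, so the C2–O1 bond is open to acid-induced ionisation (ring opening, epimerisation) and to hydrogenolysis. The electron-rich arenes and free phenols are in turn sensitive to oxidants and to stray electrophiles. The feature that makes the key step possible is that O1 joins stereogenic C2 to the arene carbon C8a. The pyran can therefore be closed at the aryl–oxygen bond while the C2–O bond, and with it the configuration, stays untouched. In the open-chain precursor C8a lies between the chain-bearing C4a and C8–H, so a leaving group there can only lead to the six-membered ring.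

## Retrosynthesis

**18 from 17.** The last simplification replaces C8'–H of unit B by C8'–Br. The bromide is a blocking group that forces the bridge onto C6 of unit B. The forward step must remove it without cleaving the two benzylic C2–O1 bonds.

**17 from 12 and 15 (through 16).** The bond between the bridge carbon and C6 of unit B is cut. The electrophile is ortho-quinone methide 16, released from phenolic Mannich base 15. The nucleophile is bromophenol 12, whose only free ring position is C6. A three-component condensation of two monomers with formaldehyde would be the obvious neighbour, but it would give 6–6', 8–8' and 6–8' bridges and oligomers side by side. Here each partner has one role and one reactive site. The cut turns the dimer into two monomers of the same skeleton. The forward reaction must generate 16 without acid and let 12 win against the other nucleophiles present.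

**12 and 15 from 11.** Both partners come from one aryl bromide. Removal of the MOM group gives 12. Bromine–lithium exchange, capture of aryllithium 13 by an iminium salt (14) and MOM removal give 15. Functionalising the two halves separately would require the C6/C8 choice to be made twice with the same outcome. Deriving both from 11 makes the outcomes match by construction. Because the two units are identical, the route reaches 18 whichever of the two positions is brominated, provided only one is.

**11 from 10.** The C8–Br bond is cut. Bromination is placed at the ether stage, where 5,7-dialkoxyflavans react with a single equivalent of NBS at one position.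

**10 from 9 (key disconnection).** The C8a–O1 bond is cut. The neighbouring cut at O1–C2 would require a substitution at the benzylic stereocentre, with the risk of ionisation. The cut at C4–C4a would require a Friedel–Crafts closure on a ring with two open positions. The aryl–oxygen cut leaves a secondary carbinol and an aryl bromide, and the forward C–O coupling never touches the bonds of the stereocentre. The precursor 9 is an open-chain bromoarene with one stereocentre. The forward reaction must favour C–O reductive elimination over β-hydride elimination.

**9 from 8, 7, and from 5 plus 6.** The carbinol stereocentre is traced to aryl ketone 8 and set by catalytic transfer hydrogenation. The C2–C3 bond (flavan numbering) is traced to a Claisen–Schmidt condensation of aldehyde 5 with acetophenone 6, followed by saturation of enone 7. A benzylic alkylation route to 8 would be longer. The saturation must spare the C–Br bond.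

**5 from 4, 3 and 1.** The arene is traced to symmetric diol 1. An arene whose two oxygens are already differentiated would offer three competing activated positions to a formylating agent. In 1 the two positions next to bromine are equivalent, so formylation gives a single aldehyde 3. The aldehyde then differentiates the hydroxyls through its hydrogen bond: the free para hydroxyl takes the MOM group (4) and the chelated ortho hydroxyl the methyl group (5).

## Roads not taken

**Alternative 1:** The cut runs through ring A of unit A itself: C7–C8, C8a–C4a and C6–C7 are taken apart. This leads to cyclobutenone A2, a 3-methoxycyclobutenone whose side chain ends in the alkynyl ether of the (S)-carbinol. The alkyne carries the finished, silyl-protected unit B on a propargylic methylene.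

- Forward step: heat or light opens the four-membered ring to a vinylketene, which adds to the tethered alkynyl ether. A second ring opening and a 6π electrocyclisation (Danheiser-type benzannulation) would give phenol A1, with the arene and pyran of unit A formed together.
- Merits: every substituent of ring A is placed by connectivity, so the C6/C8 question does not arise for this ring and no blocking group is needed. The C2–O bond is not touched.
- Weak points: A2 is an alkynyl ether of a secondary benzylic alcohol with β-hydrogens. Such ethers fragment by retro-ene loss of an alkene at temperatures close to those needed to open the cyclobutenone. Making this ether is itself long. Unit B must first be prepared by another flavan synthesis and functionalised at C6, so the regiochemical problem returns there and the identity of the two halves is not used.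
- Comparison: in regiochemical certainty on unit A this road is better than the chosen plan, which depends on an electrophilic bromination. The chosen plan sets against it that the bromination only has to be uniform, not of a particular sense, and that one eight-step monomer synthesis supplies both halves.

**Alternative 2:** Both C2–phenyl bonds are cut. The precursor is bis(2-ethoxy-2H-chromene) A4, a mixture of acetal stereoisomers on the complete methylene-bridged core. The partner is phenylboronic acid A5.

- Forward step: a zerovalent nickel catalyst with a chiral TADDOL-derived phosphonite would ionise each acetal and transfer phenyl enantioselectively. This would give bis(2H-chromene) A3 with both stereocentres, whatever the configuration of the acetal carbons.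
- Merits: both stereocentres and both aryl groups arise in one catalytic step from racemic material. The aryl group enters last, which suits analogue work. The double reaction raises the enantiomeric purity of the homochiral product at the cost of a diastereomer.
- Weak points: the unsymmetrical 8–CH2–6' core must be built before the key step, which does nothing for that central problem. Any shortfall in selectivity at either site appears as a diastereomer. The 5,7-dioxygenated benzopyrylium ions are strongly stabilised, which helps ionisation but not capture at the metal. A3 still needs hydrogenation of two C3=C4 bonds next to C2–O bonds that are allylic as well as benzylic, and removal of two silyl ethers.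
- Comparison: this road is better for late variation of the 2-aryl group. In stereochemical step economy it is no better, since the chosen plan also creates its stereocentre in one operation on a shared monomer. The chosen plan sets against it the reliability of transfer hydrogenation of a simple aryl alkyl ketone and the absence of a late alkene hydrogenation beside a labile ether.

**Alternative 3:** The C4–C4a bond of unit A is cut. In precursor A7 unit A is still an open phloroglucinol. O1 carries the (S)-3-iodo-1-phenylpropyl chain, C8 carries the methylene to benzyl-protected unit B, and C4a is unsubstituted.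

- Forward step: with a carbonate base at high dilution the phenoxide attacks the primary iodide through C4a, the ring carbon para to the phenoxide oxygen. Tautomerisation of the dienone gives A6 and closes the pyran.
- Merits: no transition metal is needed. The reacting carbon is C4, so C2 is untouched. C4a is the only ring carbon within reach.
- Weak points: intermolecular O-alkylation and elimination of HI compete with a C-alkylation that must pass through a dearomatised intermediate. The secondary benzylic aryl ether of A7 has to be made with defined configuration on a doubly ortho-substituted phenol, an etherification with inversion at a benzylic carbon that is prone to partial racemisation. Three oxygens of ring A must be told apart while unit B is already attached, and unit B again needs its own route.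
- Comparison: this road avoids palladium and the blocking bromide, and it protects the stereocentre during ring closure as well as the chosen plan does. The chosen plan sets against it that its stereocentre comes from a catalytic ketone reduction, not from a stereospecific etherification, and that its ring closure has direct precedent with secondary carbinols.

Key step: step 7

## Route

Remark: ring positions follow flavan numbering (chroman = 3,4-dihydro-2H-chromene); before ring closure the arene is numbered from the chain-bearing carbon. 5-Bromobenzene-1,3-diol and racemic 2-(di-tert-butylphosphino)-1,1'-binaphthyl are taken to be commercial.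

Step 1
Reactants: 1 5-bromobenzene-1,3-diol
Product: 3 2-bromo-4,6-dihydroxybenzaldehyde, via iminium chloride 2 (not isolated)
Conditions: POCl3, DMF, MeCN, −15 °C to rt; then H2O, 50 °C
Reagents that add atoms: N,N-dimethylformamide CN(C)C=O; water O
Why: Vilsmeier–Haack formylation; the two equivalent positions next to bromine are para to one hydroxyl and ortho to the other and less crowded than the position between the hydroxyls, as in the formylation of other 5-substituted resorcinols, and hydrolysis of iminium salt 2 releases the aldehyde.

Step 2
Reactants: 3 2-bromo-4,6-dihydroxybenzaldehyde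
Product: 4 2-bromo-6-hydroxy-4-(methoxymethoxy)benzaldehyde
Conditions: MOMCl (1.05 equiv), K2CO3, acetone, 0 °C to rt
Reagents that add atoms: chloromethyl methyl ether COCCl
Why: Williamson-type O-alkylation; the 6-hydroxyl is held in a hydrogen bond to the aldehyde, so the more acidic para hydroxyl reacts first, the usual selectivity of 2,4-dihydroxybenzaldehydes.

Step 3
Reactants: 4 2-bromo-6-hydroxy-4-(methoxymethoxy)benzaldehyde
Product: 5 2-bromo-6-methoxy-4-(methoxymethoxy)benzaldehyde
Conditions: MeI, K2CO3, DMF, rt
Reagents that add atoms: iodomethane CI
Why: Williamson methylation of the remaining chelated phenol; the MOM ether, aldehyde and aryl bromide are inert to these conditions.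

Step 4
Reactants: 5 2-bromo-6-methoxy-4-(methoxymethoxy)benzaldehyde, 6 acetophenone
Product: 7 (2E)-3-[2-bromo-6-methoxy-4-(methoxymethoxy)phenyl]-1-phenylprop-2-en-1-one
Conditions: KOH (aq.), EtOH, 0 °C to rt
Reagents that add atoms: none
Why: Claisen–Schmidt condensation (aldol addition and E1cB dehydration) of a non-enolisable aldehyde with a methyl ketone gives the thermodynamic E enone; MOM ether and aryl bromide are stable to hydroxide.

Step 5
Reactants: 7 (2E)-3-[2-bromo-6-methoxy-4-(methoxymethoxy)phenyl]-1-phenylprop-2-en-1-one
Product: 8 3-[2-bromo-6-methoxy-4-(methoxymethoxy)phenyl]-1-phenylpropan-1-one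
Conditions: H2 (3 atm), RhCl(PPh3)3 (5 mol%), toluene/EtOH, 40 °C
Reagents that add atoms: none
Why: Homogeneous hydrogenation with RhCl(PPh3)3 saturates the disubstituted C=C bond of the enone and leaves the aryl ketone and the aryl C–Br bond alone, which a heterogeneous palladium catalyst would not.

Step 6
Reactants: 8 3-[2-bromo-6-methoxy-4-(methoxymethoxy)phenyl]-1-phenylpropan-1-one
Product: 9 (1S)-3-[2-bromo-6-methoxy-4-(methoxymethoxy)phenyl]-1-phenylpropan-1-ol
Conditions: RuCl(p-cymene)[(S,S)-TsDPEN] (1 mol%), HCO2H/Et3N (5:2), EtOAc, 30 °C
Reagents that add atoms: none
Why: Noyori–Ikariya asymmetric transfer hydrogenation of an aryl alkyl ketone; the (S,S) complex delivers hydride to the Re face, the CH/π contact between its arene ligand and the phenyl ring fixing the orientation, which gives the S carbinol as it does with acetophenone.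

Step 7
Reactants: 9 (1S)-3-[2-bromo-6-methoxy-4-(methoxymethoxy)phenyl]-1-phenylpropan-1-ol
Product: 10 (2S)-5-methoxy-7-(methoxymethoxy)-2-phenylchroman
Conditions: Pd(OAc)2 (3 mol%), 2-(di-tert-butylphosphino)-1,1'-binaphthyl (4 mol%), Cs2CO3, toluene, 80 °C
Reagents that add atoms: none
Why: This is an intramolecular Buchwald–Hartwig-type aryl etherification, and the closest known reaction type is the palladium-catalysed cyclisation of aryl bromides carrying a tethered secondary alcohol to chromans. Zerovalent palladium, formed in situ from Pd(OAc)2 and the phosphine, inserts into the C–Br bond. Cs2CO3 deprotonates the carbinol, and the alkoxide displaces bromide on divalent palladium to give a seven-membered aryl(alkoxo)palladium chelate. C(sp2)–O reductive elimination from this chelate forms the C8a–O1 bond and closes the pyran as a six-membered ring. No stereocentre is created: the carbinol C–O bond is never broken, so the S configuration from step 6 is carried into C2 with retention. The selectivity required is reductive elimination over β-hydride elimination of the secondary alkoxide, and the bulky, electron-rich di-tert-butyl biaryl phosphine secures it by keeping palladium monoligated and crowded. Regiochemistry is not in question, because the bromide lies between the chain-bearing carbon and a ring C–H, so only the six-membered closure is possible. The MOM and methyl ethers are inert to carbonate in toluene.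

Step 8
Reactants: 10 (2S)-5-methoxy-7-(methoxymethoxy)-2-phenylchroman
Product: 11 (2S)-8-bromo-5-methoxy-7-(methoxymethoxy)-2-phenylchroman
Conditions: NBS (1.0 equiv), CH2Cl2, −20 °C to 0 °C, dark
Reagents that add atoms: N-bromosuccinimide O=C1CCC(=O)N1Br
Why: Electrophilic aromatic bromination; in 5,7-dialkoxyflavans NBS attacks C8, flanked by the tied-back ring oxygen, before the more crowded C6, as in O-alkylated flavan-3-ols, and one equivalent at low temperature should stop at the monobromide. Since step 12 joins a C6 to a C8 of two identical units, the route only needs the bromine at one uniform position.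

Step 9
Reactants: 11 (2S)-8-bromo-5-methoxy-7-(methoxymethoxy)-2-phenylchroman
Product: 12 (2S)-8-bromo-5-methoxy-2-phenylchroman-7-ol
Conditions: conc. HCl (cat.), MeOH, 40 °C
Reagents that add atoms: none
Why: Acid-catalysed acetal exchange removes the MOM group as dimethoxymethane; the benzylic C2–O1 bond has only an unactivated phenyl to stabilise a cation and should not ionise under these mild conditions.

Step 10
Reactants: 11 (2S)-8-bromo-5-methoxy-7-(methoxymethoxy)-2-phenylchroman
Product: 14 1-[(2S)-5-methoxy-7-(methoxymethoxy)-2-phenylchroman-8-yl]-N,N-dimethylmethanamine, via aryllithium 13 (not isolated)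
Conditions: n-BuLi (1.1 equiv), THF, −78 °C; then CH2=NMe2+ I−, −78 °C to rt
Reagents that add atoms: N,N-dimethylmethyleneiminium iodide C=[N+](C)C.[I-]
Why: Bromine–lithium exchange is faster than deprotonation at −78 °C and gives an aryllithium chelated by the flanking MOM and ring oxygens; its addition to the preformed iminium salt is a Mannich-type aminomethylation of an organolithium and places the one-carbon unit exactly where the bromine was.

Step 11
Reactants: 14 1-[(2S)-5-methoxy-7-(methoxymethoxy)-2-phenylchroman-8-yl]-N,N-dimethylmethanamine
Product: 15 (2S)-8-[(dimethylamino)methyl]-5-methoxy-2-phenylchroman-7-ol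
Conditions: HCl (2 equiv), MeOH, 40 °C; then aq. NaHCO3
Reagents that add atoms: none
Why: Acid-catalysed MOM removal as in step 9; the amine is protonated during the reaction, which keeps it from leaving, and neutralisation returns the hydrogen-bonded phenolic Mannich base.

Step 12
Reactants: 15 (2S)-8-[(dimethylamino)methyl]-5-methoxy-2-phenylchroman-7-ol, 12 (2S)-8-bromo-5-methoxy-2-phenylchroman-7-ol
Product: 17 (2S)-8-bromo-6-{[(2S)-7-hydroxy-5-methoxy-2-phenylchroman-8-yl]methyl}-5-methoxy-2-phenylchroman-7-ol, via ortho-quinone methide 16 (not isolated)
Conditions: 12 (3 equiv), toluene, 110 °C, slow addition of 15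
Reagents that add atoms: none
Why: Thermal loss of dimethylamine from the phenolic Mannich base gives ortho-quinone methide 16, which phenol 12 captures in a Michael-type C-alkylation at C6, its only free ring position; O-alkylation is reversible and drains into the C-benzylated phenol. Excess 12 and slow addition of 15 keep 16 from reacting with the free C6 of 15 or of 17.

Step 13
Reactants: 17 (2S)-8-bromo-6-{[(2S)-7-hydroxy-5-methoxy-2-phenylchroman-8-yl]methyl}-5-methoxy-2-phenylchroman-7-ol
Product: 18 (2S)-8-{[(2S)-7-hydroxy-5-methoxy-2-phenylchroman-6-yl]methyl}-5-methoxy-2-phenylchroman-7-ol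
Conditions: H2 (1 atm), Pd/C (10% Pd on carbon), NaOAc, MeOH/EtOAc, rt
Reagents that add atoms: none
Why: Catalytic hydrodebromination of the aryl bromide is much faster than hydrogenolysis of the benzylic C2–O1 ethers at 1 atm, as in the removal of C8 bromine blocking groups from flavan oligomers; NaOAc takes up HBr so that no acid reaches the pyran rings.

## Compound list

1 | 5-bromobenzene-1,3-diol | Oc1cc(O)cc(Br)c1 | starting material
2 | [(2-bromo-4,6-dihydroxyphenyl)methylidene]dimethylammonium chloride | C[N+](C)=Cc1c(O)cc(O)cc1Br.[Cl-] | intermediate
3 | 2-bromo-4,6-dihydroxybenzaldehyde | O=Cc1c(O)cc(O)cc1Br | intermediate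
4 | 2-bromo-6-hydroxy-4-(methoxymethoxy)benzaldehyde | COCOc1cc(O)c(C=O)c(Br)c1 | intermediate
5 | 2-bromo-6-methoxy-4-(methoxymethoxy)benzaldehyde | COCOc1cc(OC)c(C=O)c(Br)c1 | intermediate
6 | acetophenone | CC(=O)c1ccccc1 | starting material
7 | (2E)-3-[2-bromo-6-methoxy-4-(methoxymethoxy)phenyl]-1-phenylprop-2-en-1-one | COCOc1cc(OC)c(/C=C/C(=O)c2ccccc2)c(Br)c1 | intermediate
8 | 3-[2-bromo-6-methoxy-4-(methoxymethoxy)phenyl]-1-phenylpropan-1-one | COCOc1cc(OC)c(CCC(=O)c2ccccc2)c(Br)c1 | intermediate
9 | (1S)-3-[2-bromo-6-methoxy-4-(methoxymethoxy)phenyl]-1-phenylpropan-1-ol | COc1cc(OCOC)cc(Br)c1CC[C@@H](c1ccccc1)O | intermediate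
10 | (2S)-5-methoxy-7-(methoxymethoxy)-2-phenylchroman | COc1cc(OCOC)cc2c1CC[C@@H](c1ccccc1)O2 | intermediate
11 | (2S)-8-bromo-5-methoxy-7-(methoxymethoxy)-2-phenylchroman | COc1cc(OCOC)c(Br)c2c1CC[C@@H](c1ccccc1)O2 | intermediate
12 | (2S)-8-bromo-5-methoxy-2-phenylchroman-7-ol | COc1cc(O)c(Br)c2c1CC[C@@H](c1ccccc1)O2 | intermediate
13 | [(2S)-5-methoxy-7-(methoxymethoxy)-2-phenylchroman-8-yl]lithium | COc1cc(OCOC)c([Li])c2c1CC[C@@H](c1ccccc1)O2 | intermediate
14 | 1-[(2S)-5-methoxy-7-(methoxymethoxy)-2-phenylchroman-8-yl]-N,N-dimethylmethanamine | COc1cc(OCOC)c(CN(C)C)c2c1CC[C@@H](c1ccccc1)O2 | intermediate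
15 | (2S)-8-[(dimethylamino)methyl]-5-methoxy-2-phenylchroman-7-ol | COc1cc(O)c(CN(C)C)c2c1CC[C@@H](c1ccccc1)O2 | intermediate
16 | (2S)-5-methoxy-8-methylidene-2-phenyl-3,4-dihydro-2H-chromen-7(8H)-one | COC1=CC(=O)C(=C)C2=C1CC[C@@H](c1ccccc1)O2 | intermediate
17 | (2S)-8-bromo-6-{[(2S)-7-hydroxy-5-methoxy-2-phenylchroman-8-yl]methyl}-5-methoxy-2-phenylchroman-7-ol | COc1cc(O)c(Cc2c(O)c(Br)c3c(c2OC)CC[C@@H](c2ccccc2)O3)c2c1CC[C@@H](c1ccccc1)O2 | intermediate
18 | (2S)-8-{[(2S)-7-hydroxy-5-methoxy-2-phenylchroman-6-yl]methyl}-5-methoxy-2-phenylchroman-7-ol (CNP0178097.1) | COc1cc(O)c(Cc2c(O)cc3c(c2OC)CC[C@@H](c2ccccc2)O3)c2c1CC[C@@H](c1ccccc1)O2 | target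

## Step count and least certain steps

Total step count: 13. Longest linear sequence: 12 steps (steps 1 to 8, then 10, 11, 12 and 13); the branch through step 9 joins at step 12.

**Step 7 (key step).** What may go wrong is β-hydride elimination from the aryl(alkoxo)palladium intermediate outrunning C–O reductive elimination. That would oxidise the carbinol back to the ketone and remove bromine from the arene. Slow turnover at the ortho-substituted bromide is the second risk. The fallback closes the other C–O bond. It sets out from ketone 8. Transfer hydrogenation with the enantiomeric complex RuCl(p-cymene)[(R,R)-TsDPEN] would give (1R)-3-[2-bromo-6-methoxy-4-(methoxymethoxy)phenyl]-1-phenylpropan-1-ol F1. Bromine–lithium exchange on its lithium alkoxide (n-BuLi, 2.2 equiv) and capture with B(OMe)3 would give {2-[(3R)-3-hydroxy-3-phenylpropyl]-3-methoxy-5-(methoxymethoxy)phenyl}boronic acid F2. Alkaline H2O2 would oxidise this to (1R)-3-[2-hydroxy-6-methoxy-4-(methoxymethoxy)phenyl]-1-phenylpropan-1-ol F3. A Mitsunobu cyclisation (PPh3, diisopropyl azodicarboxylate, THF) would then form O1–C2 with inversion and come back to the route at 10.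

**Step 12.** What may go wrong is capture of the quinone methide by the free C6 of its own precursor 15 or of product 17 instead of by 12, which leads to oligomers. Sluggish thermal release of the amine is the second risk. The fallback forms the bridge by carbonyl addition and sets out from 12. Magnesium-mediated ortho-formylation (MgCl2, Et3N, paraformaldehyde) can only occur at C6 and would give (2S)-8-bromo-7-hydroxy-5-methoxy-2-phenylchroman-6-carbaldehyde F4. MOM protection (MOMCl, NaH, DMF) would give (2S)-8-bromo-5-methoxy-7-(methoxymethoxy)-2-phenylchroman-6-carbaldehyde F5. Aryllithium 13, made from 11 as in step 10, would add to F5 to give [(2S)-8-bromo-5-methoxy-7-(methoxymethoxy)-2-phenylchroman-6-yl][(2S)-5-methoxy-7-(methoxymethoxy)-2-phenylchroman-8-yl]methanol F6 as both carbinol epimers. Ionic hydrogenation (Et3SiH, CF3CO2H, CH2Cl2, −20 °C) would remove the carbinol oxygen and give (2S)-8-bromo-5-methoxy-7-(methoxymethoxy)-6-{[(2S)-5-methoxy-7-(methoxymethoxy)-2-phenylchroman-8-yl]methyl}-2-phenylchroman F7. Methanolic HCl would then remove both MOM groups and come back to the route at 17.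

**Step 10.** What may go wrong is slow capture of the aryllithium by the sparingly soluble iminium salt, so that protonation or butylation by the 1-bromobutane formed in the exchange competes. Deprotonation at benzylic C2 is a lesser risk. The fallback sets out from 11. The same aryllithium would be trapped with DMF to give (2S)-5-methoxy-7-(methoxymethoxy)-2-phenylchroman-8-carbaldehyde F8. Reductive amination with Me2NH and NaBH(OAc)3 would come back to the route at 14.

**Step 13.** What may go wrong is hydrogenolysis of a benzylic C2–O1 bond alongside or after C–Br cleavage, which would open a pyran ring. The fallback is a radical chain reduction with Bu3SnH and AIBN in toluene at 90 °C. It sets out from 17 and arrives directly at 18; it makes no new compound (F0).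

**Step 5.** What may go wrong is slow hydrogenation of the hindered alkene, so that forcing conditions begin to remove bromine or reduce the ketone. The fallback is conjugate hydride delivery with catalytic [(Ph3P)CuH]6, PhMe2SiH and t-BuOH in toluene. It sets out from 7 and comes back to the route at 8; it makes no new compound (F0).

## Further compounds

F1 | step 7 | (1R)-3-[2-bromo-6-methoxy-4-(methoxymethoxy)phenyl]-1-phenylpropan-1-ol | COc1cc(OCOC)cc(Br)c1CC[C@H](c1ccccc1)O
F2 | step 7 | {2-[(3R)-3-hydroxy-3-phenylpropyl]-3-methoxy-5-(methoxymethoxy)phenyl}boronic acid | COc1cc(OCOC)cc(B(O)O)c1CC[C@H](c1ccccc1)O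
F3 | step 7 | (1R)-3-[2-hydroxy-6-methoxy-4-(methoxymethoxy)phenyl]-1-phenylpropan-1-ol | COc1cc(OCOC)cc(O)c1CC[C@H](c1ccccc1)O
F4 | step 12 | (2S)-8-bromo-7-hydroxy-5-methoxy-2-phenylchroman-6-carbaldehyde | COc1c(C=O)c(O)c(Br)c2c1CC[C@@H](c1ccccc1)O2
F5 | step 12 | (2S)-8-bromo-5-methoxy-7-(methoxymethoxy)-2-phenylchroman-6-carbaldehyde | COc1c(C=O)c(OCOC)c(Br)c2c1CC[C@@H](c1ccccc1)O2
F6 | step 12 | [(2S)-8-bromo-5-methoxy-7-(methoxymethoxy)-2-phenylchroman-6-yl][(2S)-5-methoxy-7-(methoxymethoxy)-2-phenylchroman-8-yl]methanol (both carbinol epimers) | COc1cc(OCOC)c(C(O)c2c(OCOC)c(Br)c3c(c2OC)CC[C@@H](c2ccccc2)O3)c2c1CC[C@@H](c1ccccc1)O2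
F7 | step 12 | (2S)-8-bromo-5-methoxy-7-(methoxymethoxy)-6-{[(2S)-5-methoxy-7-(methoxymethoxy)-2-phenylchroman-8-yl]methyl}-2-phenylchroman | COc1cc(OCOC)c(Cc2c(OCOC)c(Br)c3c(c2OC)CC[C@@H](c2ccccc2)O3)c2c1CC[C@@H](c1ccccc1)O2
F8 | step 10 | (2S)-5-methoxy-7-(methoxymethoxy)-2-phenylchroman-8-carbaldehyde | COc1cc(OCOC)c(C=O)c2c1CC[C@@H](c1ccccc1)O2
F0 | step 13 | none | none
F0 | step 5 | none | none
A1 | alternative 1 | (2S)-8-{[(2S)-7-{[tert-butyl(dimethyl)silyl]oxy}-5-methoxy-2-phenylchroman-6-yl]methyl}-5-methoxy-2-phenylchroman-7-ol | COc1cc(O)c(Cc2c(O[Si](C)(C)C(C)(C)C)cc3c(c2OC)CC[C@@H](c2ccccc2)O3)c2c1CC[C@@H](c1ccccc1)O2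
A2 | alternative 1 | 3-methoxy-2-[(3S)-3-phenyl-3-({3-[(2S)-7-{[tert-butyl(dimethyl)silyl]oxy}-5-methoxy-2-phenylchroman-6-yl]prop-1-yn-1-yl}oxy)propyl]cyclobut-2-en-1-one | COC1=C(CC[C@@H](c2ccccc2)OC#CCc2c(O[Si](C)(C)C(C)(C)C)cc3c(c2OC)CC[C@@H](c2ccccc2)O3)C(=O)C1
A3 | alternative 2 | (2S)-7-{[tert-butyl(dimethyl)silyl]oxy}-8-{[(2S)-7-{[tert-butyl(dimethyl)silyl]oxy}-5-methoxy-2-phenyl-2H-chromen-6-yl]methyl}-5-methoxy-2-phenyl-2H-chromene | COc1cc(O[Si](C)(C)C(C)(C)C)c(Cc2c(O[Si](C)(C)C(C)(C)C)cc3c(c2OC)C=C[C@@H](c2ccccc2)O3)c2c1C=C[C@@H](c1ccccc1)O2
A4 | alternative 2 | 7-{[tert-butyl(dimethyl)silyl]oxy}-8-{[7-{[tert-butyl(dimethyl)silyl]oxy}-2-ethoxy-5-methoxy-2H-chromen-6-yl]methyl}-2-ethoxy-5-methoxy-2H-chromene (mixture of acetal stereoisomers) | CCOC1C=Cc2c(OC)cc(O[Si](C)(C)C(C)(C)C)c(Cc3c(O[Si](C)(C)C(C)(C)C)cc4OC(OCC)C=Cc4c3OC)c2O1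
A5 | alternative 2 | phenylboronic acid | OB(O)c1ccccc1
A6 | alternative 3 | (2S)-8-{[(2S)-7-(benzyloxy)-5-methoxy-2-phenylchroman-6-yl]methyl}-5-methoxy-2-phenylchroman-7-ol | COc1cc(O)c(Cc2c(OCc3ccccc3)cc3c(c2OC)CC[C@@H](c2ccccc2)O3)c2c1CC[C@@H](c1ccccc1)O2
A7 | alternative 3 | 2-{[(2S)-7-(benzyloxy)-5-methoxy-2-phenylchroman-6-yl]methyl}-3-[(1S)-3-iodo-1-phenylpropoxy]-5-methoxyphenol | COc1cc(O)c(Cc2c(OCc3ccccc3)cc3c(c2OC)CC[C@@H](c2ccccc2)O3)c(O[C@@H](CCI)c2ccccc2)c1
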